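## Structural features

The target is a C20 tetracycle in which cyclohexane ring A (C4–C9) carries an α-methylene carboxylic acid (C1–C3) on C4 and is cis-fused along C7–C8 to the δ-lactone ring B (C7, C8, C10, O11, C12, C13). The quaternary C13 is the spiro atom shared with cyclohexanone ring C (C13, C14, C15, C16, C20, C19). Ring C is spanned between C16 and C19 by the O17–C18 unit of tetrahydrofuran ring D, so rings C and D form a 6-oxabicyclo[3.2.1]octanone with the CMe2 carbon C20 as one-atom bridge. There are six stereocentres, C4, C7 and C8 on ring A and C13, C16 and C19 on ring C; C8, C7, C13 and C19 stand in a row and C16 is tied to C19 by the bridge. On the chair of ring A the acrylic acid and C13 are equatorial and trans across the ring, whereas the lactone carbonyl C10 is axial, so C8 bears an epimerisable hydrogen in the less obviously favoured cis arrangement; on ring C the lactone methylene C12 is trans to C18 and ring A is cis to it. Sensitive groups are the β-alkoxy ketone C14/C16 (retro-oxa-Michael opening with base), C8–H next to the lactone carbonyl, the lactone towards alkoxide, and the acrylic acid as an acceptor. The real difficulty is the C7–C13 bond, which joins a ring methine to a fully substituted spiro carbon wedged between the C14 carbonyl and C19, together with the relay of configuration from ring C to ring A and the orientation of the two arms on C13. The key step exploits the 1,5-dicarbonyl array C14(=O)–C13–C7–C8–C10(=O): C13 is α to the ring C ketone, C7 is β and C8 is α to C10, and C9 hangs on C8, so C7–C13 is a conjugate-addition bond, C8–C9 an enolate-alkylation bond, and ring A can be closed on an open chain in the same operation that joins it to ring C.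

## Logic of the disconnections

**C3 carboxyl (33 ⇒ 32).** No skeletal bond is cut; the acid is taken back to the aldehyde. A free acrylic acid would quench every enolate of the route, so it is made last. The demand is an aldehyde oxidation that leaves the enolisable ketone, the lactone and the ether alone.

**O17–C16, ring D (32 ⇒ 30).** The β-alkoxy ketone is opened to a C18 hydroxyl (carried as a silyl ether) and a C15=C16 enone. This removes the bridge and one stereocentre, and it leaves a ketone with no enolisable position, which is what permits the base chemistry at C13 and C8. The forward step needs the C18 oxygen axial on ring C so that it can reach C16, under conditions that do not touch C8.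

**C3–O (30 ⇒ 28).** The formyl group is taken back to the methyl of an isopropenyl group. The side chain then travels as an inert hydrocarbon. The forward step needs allylic oxidation at the methyl and not at the C4 methine.

**C8–H (28 ⇒ 26).** Only the configuration at C8 changes. The ring-forming step delivers the ester trans to C13, so the cis fusion is set afterwards on the lactone, where C8–H is the only acidic hydrogen. The demand is kinetic protonation of the ring-fusion enolate from the C7–H face.

**C12–C13 and O11–C10, ring B (26 ⇒ 22 + 23).** The lactone is cut to a methyl ester on C8 and a one-carbon electrophile on C13. This removes the quaternary centre and a ring. The forward aldol must place C12 on the face of C13 anti to C18, so that ring A ends up cis to C18.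

**C7–C13 and C8–C9, ring A (22 ⇒ 6 + 19).** Both bonds are cut in one retrosynthetic step, the first as a conjugate addition and the second as an alkylation. This splits the molecule into two fragments of similar size, each with one stereocentre. The forward step must pair the enolate face anti to C18 with the correct enoate face, and must close the ring before the adduct enolate is lost.

**Fragment 1 (6 ⇒ 5 ⇒ 4 ⇒ 1 + 2).** O–Si, then C18–O back to C18–Si, then C18–C19. The symmetric dienone 1 has two homotopic β-carbons, so one catalytic conjugate addition of the hydroxymethyl equivalent from 2 sets C19 and leaves the enone in place. The demand is enantiotopic-face selection by the catalyst.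

**Fragment 2 (19 ⇒ 17 + 18 ⇒ 15 ⇒ 14 ⇒ 13 ⇒ 10 + 11 ⇒ 7 + 8).** C7=C8 is cut by olefination, the aldehyde is traced to a terminal alkyne, C9–I to C9–OH and to the acyl carbon of an auxiliary imide, and C4–C5 to a deconjugative alkylation. The alkylation creates the isopropenyl group and C4 together from a commercial acid chloride. The demand is α-alkylation of a dienolate under auxiliary control.

## Other disconnections considered

**Alternative 1:** The cut is through C7–C8 and C4–C9: ring A becomes an (E,E)-diene on C13 and an acrylate on O11. The forward key step would be thermal intramolecular Diels–Alder reaction of acrylate A1 to cycloadduct A2, closing rings A and B together.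
- In its favour: two rings, two C–C bonds and three stereocentres arise without a reagent. The spiro centre and the bridged rings C and D are in place beforehand, so C13 is not built under pressure from ring A. The cis fusion at C8 would come straight from the tether; on this point the alternative is better than the chosen plan, which corrects C8 in a separate step. No enolate is involved, so the proton-transfer problem of the chosen step does not exist.
- Against it: ester tethers prefer the conformation that holds diene and dienophile apart, so high temperature and acrylate polymerisation are to be expected. The diene face is selected only by the quaternary C13, whose two ring arms differ little. C4 would emerge cis to C13 and need epimerisation after ketal removal. C5=C6 must then be hydrogenated and the methyl ketone converted to the acrylic acid, about six further operations. A1 itself needs a long linear build.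
- Comparison: better in rings formed per step and at C8, equal in where C13 sits relative to C7, worse at C4, in convergence and in total step count.

**Alternative 2:** The cut is C18–C19 and C12–C13. The forward key step would oxidise the carboxylate of oxyacetic acid A3 with photoexcited [Ir(dF(CF3)ppy)2(dtbbpy)]PF6. Loss of CO2 gives an alkoxymethyl radical, which closes 5-exo-trig onto C19 of the C13=C19 enone; the α-keto radical is reduced to the C13 enolate, which is to add to formaldehyde 23 to give A4.
- In its favour: a radical is indifferent to the crowding at C19, and the tether forces C19 cis to the C16 oxygen, which equals the chosen plan, where the bridge also dictates this. Ring D and the quaternary centre would form in one neutral operation, which is better step economy at that stage.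
- Against it: an enolate made by electron transfer in a carboxylate-buffered medium should be protonated long before it meets formaldehyde. In the bridged enolate the face of C13 that must take C12 is the one under the axial methyl of C20, so the C13 epimer is the likely product; the chosen plan does this aldol before the bridge exists. The cut also leaves the C7–C13 bond and the relation of ring A to C16 unsolved inside A3.
- Comparison: equal or better for ring D, worse for C13, and it does not address the main structural problem.

**Alternative 3:** The cut is C18–C19 and C7–C13 in a three-component union of 1, 3 and nitroalkene A5. The forward key step would be the copper-catalysed enantioselective addition of 3 to 1 (CuBr·SMe2, chiral ferrocenyl diphosphine), with the magnesium enolate trapped at C13 by A5 to give A6.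
- In its favour: C19 is set by the same catalytic step as in the chosen plan, so the two are equal there. The enolate is used as formed, saving a deprotonation and postponing oxidation and silylation of C18. A nitroalkene is a far better acceptor than an enoate and ring A is preformed, so there is no race between ring closure and proton transfer; on these points the alternative is better.
- Against it: C8 ends up bearing nitrogen where the carboxyl carbon C10 is needed. That requires a Nef reaction and a one-carbon homologation with a new stereochemical problem at C8. Enantiopure A5 must be made by a ring synthesis of its own. The alkoxysilane must survive to a late peroxide oxidation in the presence of the isopropenyl group.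
- Comparison: shorter up to the coupled product, longer and less certain after it.

Key step: step 10

Remark 1: in 22 the hydrogen on C13 is cis to C18 and ring A is trans to it, as attack anti to C18 requires; C13 and C8 of 22 are provisional.
Remark 2: an orthoester Claisen rearrangement of a primary 2-methylallylic alcohol would create the isopropenyl-bearing centre C4 with no source of asymmetry, so C4 is set by auxiliary-controlled deconjugative alkylation (step 5).
Remark 3: the antipode of the ferrocenyl diphosphine in step 1 is assumed to be the one that leads to (5R)-4; the mirror-image ligand would be used otherwise.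
Remark 4: CIP descriptors of a given skeleton atom change along the route as substituent priorities change; the SMILES strings are authoritative.

## Route

Step 1
Reactants: 1 4,4-dimethylcyclohexa-2,5-dien-1-one; 2 (chloromethyl)(dimethyl)(propan-2-yloxy)silane
Product: 4 (5R)-5-{[dimethyl(propan-2-yloxy)silyl]methyl}-4,4-dimethylcyclohex-2-en-1-one, via Grignard reagent 3 (not isolated)
Conditions: 2, Mg, Et2O, 35 °C; then 1, CuBr·SMe2 (5 mol %), (R)-1-[(S)-2-(diphenylphosphino)ferrocenyl]ethyldicyclohexylphosphine (6 mol %), t-BuOMe, −75 °C; aq. NH4Cl
Reagents that add atoms: none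
Why: Copper-catalysed enantioselective conjugate addition of a Grignard reagent to a cyclic enone; the chiral diphosphine–copper complex selects one of the two enantiotopic faces of a β-carbon of the symmetric dienone and so sets C19, and the magnesium dienolate formed cannot accept a second addition.

Step 2
Reactants: 4 (5R)-5-{[dimethyl(propan-2-yloxy)silyl]methyl}-4,4-dimethylcyclohex-2-en-1-one
Product: 5 (5R)-5-(hydroxymethyl)-4,4-dimethylcyclohex-2-en-1-one
Conditions: H2O2 (30 % aq.), KHF2, DMF, rt
Reagents that add atoms: hydrogen peroxide, OO
Why: Tamao oxidation replaces the C18–Si bond by C18–O without touching C19; the fluoride-promoted, non-basic variant is chosen so that neither nucleophilic epoxidation of the enone nor early addition of the new hydroxyl to C16 is invited.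

Step 3
Reactants: 5 (5R)-5-(hydroxymethyl)-4,4-dimethylcyclohex-2-en-1-one
Product: 6 (5R)-5-({[tert-butyl(dimethyl)silyl]oxy}methyl)-4,4-dimethylcyclohex-2-en-1-one
Conditions: TBSCl, imidazole, CH2Cl2, 0 °C to rt
Reagents that add atoms: tert-butyl(chloro)dimethylsilane, CC(C)(C)[Si](C)(C)Cl
Why: Standard silylation of a primary alcohol; the silyl ether keeps the C18 oxygen from adding to C16 and from quenching enolates until ring D is wanted.

Step 4
Reactants: 7 (4S)-4-benzyl-1,3-oxazolidin-2-one; 8 3-methylbut-2-enoyl chloride
Product: 10 (4S)-4-benzyl-3-(3-methylbut-2-enoyl)-1,3-oxazolidin-2-one, via lithiated oxazolidinone 9 (not isolated)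
Conditions: n-BuLi, THF, −78 °C; then 8, −78 to 0 °C
Reagents that add atoms: none
Why: N-Acylation of a lithiated Evans oxazolidinone with an acid chloride.

Step 5
Reactants: 10 (4S)-4-benzyl-3-(3-methylbut-2-enoyl)-1,3-oxazolidin-2-one; 11 3-bromoprop-1-yne
Product: 13 (4S)-4-benzyl-3-[(2S)-2-(prop-1-en-2-yl)pent-4-ynoyl]-1,3-oxazolidin-2-one, via sodium dienolate 12 (not isolated)
Conditions: NaN(SiMe3)2, THF, −78 °C; then 11, −78 to −40 °C
Reagents that add atoms: none
Why: Evans deconjugative alkylation: γ-deprotonation gives the chelated (Z)-dienolate, which reacts with the propargylic bromide at its α-carbon on the face away from the benzyl group. This creates the isopropenyl group and sets C4 as (S), the arrangement that matches C4 of the target.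

Step 6
Reactants: 13 (4S)-4-benzyl-3-[(2S)-2-(prop-1-en-2-yl)pent-4-ynoyl]-1,3-oxazolidin-2-one
Product: 14 (2S)-2-(prop-1-en-2-yl)pent-4-yn-1-ol
Conditions: LiBH4, MeOH (1 equiv), Et2O, 0 °C
Reagents that add atoms: none
Why: Reductive removal of the auxiliary by hydride attack at the exocyclic imide carbonyl; the conditions are not basic enough to epimerise or conjugate the β,γ-unsaturated α-centre, and alkyne and alkene are inert.

Step 7
Reactants: 14 (2S)-2-(prop-1-en-2-yl)pent-4-yn-1-ol
Product: 15 (3S)-3-(iodomethyl)-2-methylhex-1-en-5-yne
Conditions: I2, PPh3, imidazole, CH2Cl2, 0 °C to rt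
Reagents that add atoms: iodine, [I][I]
Why: Appel-type iodination of a primary alcohol through the alkoxyphosphonium salt; the stereocentre is not involved.

Step 8
Reactants: 15 (3S)-3-(iodomethyl)-2-methylhex-1-en-5-yne
Product: 17 (4S)-4-(iodomethyl)-5-methylhex-5-enal, via alkenylborane 16 (not isolated)
Conditions: (Sia)2BH [from BH3·SMe2 and 2-methylbut-2-ene], THF, 0 °C; then H2O2, pH 7 phosphate buffer, 0 °C to rt
Reagents that add atoms: hydrogen peroxide, OO
Why: Anti-Markovnikov monohydroboration of a terminal alkyne with a hindered dialkylborane, then oxidation of the alkenylborane to the aldehyde (C7). The 1,1-disubstituted, α-branched isopropenyl group reacts far more slowly with this borane, and the buffered oxidation spares the iodide.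

Step 9
Reactants: 17 (4S)-4-(iodomethyl)-5-methylhex-5-enal; 18 methyl 2-(dimethoxyphosphoryl)acetate
Product: 19 methyl (2E,6S)-6-(iodomethyl)-7-methylocta-2,7-dienoate
Conditions: LiCl, i-Pr2NEt, MeCN, rt
Reagents that add atoms: none
Why: Horner–Wadsworth–Emmons olefination under Masamune–Roush conditions gives the (E)-enoate; the base is too weak and too hindered to displace or eliminate the β-branched primary iodide.

Step 10
Reactants: 6 (5R)-5-({[tert-butyl(dimethyl)silyl]oxy}methyl)-4,4-dimethylcyclohex-2-en-1-one; 19 methyl (2E,6S)-6-(iodomethyl)-7-methylocta-2,7-dienoate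
Product: 22 methyl (1R,2S,5R)-2-[(1R,6R)-6-({[tert-butyl(dimethyl)silyl]oxy}methyl)-5,5-dimethyl-2-oxocyclohex-3-en-1-yl]-5-(prop-1-en-2-yl)cyclohexane-1-carboxylate, via lithium dienolate 20 (not isolated), via ester enolate 21 (not isolated)
Conditions: 6, LiN(SiMe3)2, THF, −78 °C; 19, −78 °C; then DMPU, −78 to 0 °C; aq. NH4Cl
Reagents that add atoms: none
Why: LiN(SiMe3)2 removes a hydrogen from C13, the only enolisable position of 6 (C20 is quaternary), to give the cross-conjugated dienolate 20. In the half-chair of 20 the C18 arm is pseudoaxial, so C13 adds to C7 of the (E)-enoate on the face anti to C18, through a lithium-bridged closed transition state in which the ester arm lies gauche to the enolate C–O bond on the side of the C13 hydrogen; for an E(O) cyclic enolate and an (E)-enoate this is the syn (like) pairing, and it sets C7 relative to C19. The ester enolate 21 then displaces the primary iodide at C9 in a 6-exo-tet closure of ring A through a chair in which the ring C unit on C7 and the isopropenyl group on C4 are both equatorial, which is why C4 was made with the matching (S) configuration. Allylic 1,3-strain turns C7–H into the plane of the exocyclic ester enolate, so C9 bonds to C8 anti to C13 and the ester emerges trans to C13 with all three ring A substituents equatorial; this centre and C13 are provisional and are reset in steps 12 and 11. The closest known reaction type is the Michael-initiated ring closure of ω-halo α,β-unsaturated esters with ketone and ester enolates. Two selectivities are needed: conjugate addition must outrun direct alkylation of 20, which the unhindered β-monosubstituted enoate and the β-branched iodide secure, and ring closure must outrun proton transfer from the acidic C13–H of the adduct to the ester enolate, which is why DMPU is added only after the addition, to accelerate the displacement.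

Step 11
Reactants: 22 methyl (1R,2S,5R)-2-[(1R,6R)-6-({[tert-butyl(dimethyl)silyl]oxy}methyl)-5,5-dimethyl-2-oxocyclohex-3-en-1-yl]-5-(prop-1-en-2-yl)cyclohexane-1-carboxylate; 23 formaldehyde (monomeric, from cracked paraformaldehyde)
Product: 26 trans-fused spiro lactone enone (4R,7R,8R,13S,19S; C8–H trans to C7–H; C12 trans to C18), via lithium dienolate 24 (not isolated), via lithium aldolate 25 (not isolated)
Conditions: LiN(SiMe3)2, THF, −78 to −20 °C; CH2O (THF solution), −78 to 0 °C; aq. NH4Cl
Reagents that add atoms: none
Why: The ketone α-hydrogen at C13 is several pKa units more acidic than the ester α-hydrogen at C8, so the tetrasubstituted dienolate 24 forms selectively. Allylic 1,2-strain with ring A holds the C18 arm pseudoaxial, so formaldehyde adds to C13 anti to C18 (aldol reaction), which makes C12 trans and ring A cis to C18. The alkoxide 25 then attacks the C10 methyl ester to close the δ-lactone, which also removes the aldolate from retro-aldol equilibrium.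

Step 12
Reactants: 26 trans-fused spiro lactone enone (4R,7R,8R,13S,19S)
Product: 28 cis-fused spiro lactone enone (4R,7R,8S,13S,19S; C8 epimer of 26), via lactone enolate 27 (not isolated)
Conditions: LiN(i-Pr)2, THF, −78 °C; then 2,6-di-tert-butyl-4-methylphenol, −78 °C to rt; aq. NH4Cl
Reagents that add atoms: none
Why: C8–H is the only acidic hydrogen of 26, because C13 is quaternary and C15 is vinylic. Kinetic protonation of the ring-fusion enolate 27 by a bulky phenol should come from the equatorial direction of ring A, the face of C7–H, as in the ketonisation of exocyclic cyclohexyl enols and the angular protonation of 1-decalone enolates, and this gives the cis-fused lactone with C10 axial. The hindered, weakly basic phenoxide cannot re-equilibrate the product.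

Step 13
Reactants: 28 cis-fused spiro lactone enone (4R,7R,8S,13S,19S)
Product: 30 α-methylene aldehyde of 28 (C3 as CHO), via allylic alcohol 29 (not isolated)
Conditions: SeO2 (0.5 equiv), t-BuOOH, CH2Cl2, rt; then MnO2, CH2Cl2, rt
Reagents that add atoms: tert-butyl hydroperoxide, CC(C)(C)OO (oxygen delivered through selenium dioxide, O=[Se]=O)
Why: Selenium dioxide allylic oxidation (ene reaction, then 2,3-sigmatropic shift) of a 1,1-disubstituted alkene attacks the methyl in preference to the ring methine, as known for isopropenyl terpenoids; the ring C enone has no allylic hydrogen and no enolisable position at this stage. MnO2 converges the allylic alcohol 29 and any aldehyde already formed on 30.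

Step 14
Reactants: 30 α-methylene aldehyde of 28
Product: 32 bridged keto lactone aldehyde (ring D closed; 4R,7R,8S,13S,16S,19S), via hydroxy enone 31 (not isolated)
Conditions: HF·pyridine, THF, 0 °C to rt; then CSA (cat.), CH2Cl2, rt
Reagents that add atoms: none
Why: Acidic desilylation frees the C18 hydroxyl, which adds to C16 of the protonated enone in a 5-exo-trig oxa-Michael closure. The conformer that keeps ring A equatorial on C13 is the one with C18 axial, and the bridge can form only with O17 cis to C18, which fixes C16. The acidic conditions spare C8, and the oxidised side chain is no longer an acid-sensitive electron-rich alkene.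

Step 15
Reactants: 32 bridged keto lactone aldehyde
Product: 33 target acid (4R,7R,8S,13S,16S,19S)
Conditions: NaClO2, NaH2PO4, 2-methylbut-2-ene, t-BuOH/H2O, rt
Reagents that add atoms: sodium chlorite, [Na+].[O-]Cl=O
Why: Pinnick oxidation converts the α-methylene aldehyde to the acrylic acid at about pH 4, where the β-alkoxy ketone, the lactone and C8 are stable; the alkene scavenger removes hypochlorous acid.

## Compound list

1 | 4,4-dimethylcyclohexa-2,5-dien-1-one | CC1(C)C=CC(=O)C=C1 | starting material
2 | (chloromethyl)(dimethyl)(propan-2-yloxy)silane | CC(C)O[Si](C)(C)CCl | starting material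
3 | {[dimethyl(propan-2-yloxy)silyl]methyl}magnesium chloride | CC(C)O[Si](C)(C)C[Mg]Cl | intermediate
4 | (5R)-5-{[dimethyl(propan-2-yloxy)silyl]methyl}-4,4-dimethylcyclohex-2-en-1-one | O=C1C=CC(C)(C)[C@H](C[Si](C)(C)OC(C)C)C1 | intermediate
5 | (5R)-5-(hydroxymethyl)-4,4-dimethylcyclohex-2-en-1-one | O=C1C=CC(C)(C)[C@H](CO)C1 | intermediate
6 | (5R)-5-({[tert-butyl(dimethyl)silyl]oxy}methyl)-4,4-dimethylcyclohex-2-en-1-one (ring C enone) | O=C1C=CC(C)(C)[C@H](CO[Si](C)(C)C(C)(C)C)C1 | intermediate
7 | (4S)-4-benzyl-1,3-oxazolidin-2-one | O=C1N[C@@H](Cc2ccccc2)CO1 | starting material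
8 | 3-methylbut-2-enoyl chloride | CC(C)=CC(Cl)=O | starting material
9 | N-lithio derivative of 7 | [Li]N1[C@@H](Cc2ccccc2)COC1=O | intermediate
10 | (4S)-4-benzyl-3-(3-methylbut-2-enoyl)-1,3-oxazolidin-2-one | CC(C)=CC(=O)N1[C@@H](Cc2ccccc2)COC1=O | intermediate
11 | 3-bromoprop-1-yne | C#CCBr | starting material
12 | sodium (Z)-dienolate of 10 (isopropenyl cis to ONa) | C=C(C)/C=C(\O[Na])N1[C@@H](Cc2ccccc2)COC1=O | intermediate
13 | (4S)-4-benzyl-3-[(2S)-2-(prop-1-en-2-yl)pent-4-ynoyl]-1,3-oxazolidin-2-one | C=C(C)[C@H](CC#C)C(=O)N1[C@@H](Cc2ccccc2)COC1=O | intermediate
14 | (2S)-2-(prop-1-en-2-yl)pent-4-yn-1-ol | C=C(C)[C@@H](CO)CC#C | intermediate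
15 | (3S)-3-(iodomethyl)-2-methylhex-1-en-5-yne | C=C(C)[C@@H](CI)CC#C | intermediate
16 | [(1E,4S)-4-(iodomethyl)-5-methylhexa-1,5-dien-1-yl]bis(3-methylbutan-2-yl)borane | C=C(C)[C@@H](CI)C/C=C/B(C(C)C(C)C)C(C)C(C)C | intermediate
17 | (4S)-4-(iodomethyl)-5-methylhex-5-enal | C=C(C)[C@@H](CI)CCC=O | intermediate
18 | methyl 2-(dimethoxyphosphoryl)acetate | COC(=O)CP(=O)(OC)OC | starting material
19 | methyl (2E,6S)-6-(iodomethyl)-7-methylocta-2,7-dienoate (iodo enoate) | C=C(C)[C@@H](CI)CC/C=C/C(=O)OC | intermediate
20 | lithium (3R)-3-({[tert-butyl(dimethyl)silyl]oxy}methyl)-4,4-dimethylcyclohexa-1,5-dien-1-olate | [Li]OC1=C[C@@H](CO[Si](C)(C)C(C)(C)C)C(C)(C)C=C1 | intermediate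
21 | lithium ester enolate of the open-chain Michael adduct (C7–C13 formed, C9–I intact) | C=C(C)[C@@H](CI)CC[C@H](C=C(OC)O[Li])[C@H]1C(=O)C=CC(C)(C)[C@@H]1CO[Si](C)(C)C(C)(C)C | intermediate
22 | methyl (1R,2S,5R)-2-[(1R,6R)-6-({[tert-butyl(dimethyl)silyl]oxy}methyl)-5,5-dimethyl-2-oxocyclohex-3-en-1-yl]-5-(prop-1-en-2-yl)cyclohexane-1-carboxylate (all three ring A substituents equatorial; ring A trans to C18 on ring C) | C=C(C)[C@@H]1CC[C@H]([C@@H](C1)C(=O)OC)[C@H]1C(=O)C=CC(C)(C)[C@@H]1CO[Si](C)(C)C(C)(C)C | intermediate
23 | formaldehyde | C=O | starting material
24 | lithium dienolate of 22 (C13=C14) | C=C(C)[C@@H]1CC[C@H]([C@@H](C1)C(=O)OC)C1=C(O[Li])C=CC(C)(C)[C@@H]1CO[Si](C)(C)C(C)(C)C | intermediate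
25 | lithium alkoxide of the C13-hydroxymethyl keto ester (C12 trans to C18) | C=C(C)[C@@H]1CC[C@H]([C@@H](C1)C(=O)OC)[C@]1(CO[Li])C(=O)C=CC(C)(C)[C@@H]1CO[Si](C)(C)C(C)(C)C | intermediate
26 | trans-fused spiro lactone enone silyl ether, (4R,7R,8R,13S,19S): δ-lactone ring B fused to ring A with C8–H trans to C7–H, spiro at C13 to the 4,4-dimethyl-5-(silyloxymethyl)cyclohex-2-enone ring, isopropenyl on C4 | C=C(C)[C@@H]1CC[C@@H]2[C@@H](C1)C(=O)OC[C@]21C(=O)C=CC(C)(C)[C@@H]1CO[Si](C)(C)C(C)(C)C | intermediate
27 | lithium enolate of lactone 26 (C8=C10) | C=C(C)[C@@H]1CC[C@@H]2C(C1)=C(O[Li])OC[C@]21C(=O)C=CC(C)(C)[C@@H]1CO[Si](C)(C)C(C)(C)C | intermediate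
28 | cis-fused spiro lactone enone silyl ether, (4R,7R,8S,13S,19S): C8 epimer of 26 | C=C(C)[C@@H]1CC[C@@H]2[C@H](C1)C(=O)OC[C@]21C(=O)C=CC(C)(C)[C@@H]1CO[Si](C)(C)C(C)(C)C | intermediate
29 | allylic alcohol of 28 (C3 as CH2OH) | C=C(CO)[C@@H]1CC[C@@H]2[C@H](C1)C(=O)OC[C@]21C(=O)C=CC(C)(C)[C@@H]1CO[Si](C)(C)C(C)(C)C | intermediate
30 | α-methylene aldehyde of 28 (C3 as CHO) | C=C(C=O)[C@@H]1CC[C@@H]2[C@H](C1)C(=O)OC[C@]21C(=O)C=CC(C)(C)[C@@H]1CO[Si](C)(C)C(C)(C)C | intermediate
31 | desilylated hydroxy enone aldehyde (C18–OH free) | C=C(C=O)[C@@H]1CC[C@@H]2[C@H](C1)C(=O)OC[C@]21C(=O)C=CC(C)(C)[C@@H]1CO | intermediate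
32 | bridged keto lactone aldehyde, (4R,7R,8S,13S,16S,19S): target skeleton with C3 as CHO | C=C(C=O)[C@@H]1CC[C@@H]2[C@H](C1)C(=O)OC[C@]21C(=O)C[C@@H]2OC[C@H]1C2(C)C | intermediate
33 | target acid, (4R,7R,8S,13S,16S,19S) in the skeleton numbering | C=C(C(=O)O)[C@@H]1CC[C@@H]2[C@H](C1)C(=O)OC[C@]21C(=O)C[C@@H]2OC[C@H]1C2(C)C | target

## Step count and least certain steps

Total step count: 15. Longest linear sequence: 12 steps (steps 4 to 9, then 10 to 15); steps 1 to 3 form the shorter branch.

**Step 10 (key step).** Two processes may go wrong. The ester enolate of the adduct may be quenched by proton transfer from C13–H before it displaces iodide, giving the more stable ketone enolate, which may alkylate C9 itself or survive to work-up. The pairing of enolate and enoate faces may also be imperfect, which erodes control at C7. The fallback sets out from 6 and 19 and comes back at 22 by separating the two bond formations. The conjugate addition is run as in step 10 but quenched at −78 °C with acetic acid to give the open-chain Michael adduct F1. Its ketone is masked as the trimethylsilyl dienol ether F2 (Me3SiOTf, Et3N, CH2Cl2, 0 °C; the ester is not enolised under these conditions). LiN(i-Pr)2 in THF/DMPU can then deprotonate only C8, and the same 6-exo-tet alkylation closes ring A to the cyclised silyl dienol ether F3, which dilute HCl in the work-up hydrolyses to 22.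

**Step 11.** The hindered tetrasubstituted enolate may capture monomeric formaldehyde incompletely, and the aldolate may revert by retro-aldol cleavage before it lactonises; some attack syn to C18 is also possible, because the face anti to C18 carries the pseudoaxial methyl of C20. The fallback sets out from 22 and comes back at 26. Compound 22 is converted to the triethylsilyl dienol ether F4 (LiN(SiMe3)2, Et3SiCl). A Mukaiyama-type hydroxymethylation with aqueous formaldehyde and catalytic Sc(OTf)3 in THF then gives the neutral hydroxymethyl keto ester F5 under conditions where retro-aldol cleavage is slow. Catalytic p-TsOH in toluene closes the lactone to 26.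

**Step 12.** Protonation may occur from the axial direction of ring A, or the enolate and product may exchange protons during the quench; either returns the trans-fused lactone. The fallback sets out from 22 and comes back at 28 by inverting C8 before the lactone exists. With 2.2 equivalents of LiN(i-Pr)2, 22 gives the dianion (C13 dienolate and C8 ester enolate). In the exocyclic ester enolate, allylic 1,3-strain pushes the large C7 substituent axial, and protonation with the same hindered phenol then occurs anti to it, as in the ketonisation of 2-substituted exocyclic enols, to give the cis ester F6. Under the conditions of step 11, F6 should lactonise directly to 28.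

**Step 1.** The catalyst may discriminate poorly between the enantiotopic faces of a β-carbon with this α-silyl Grignard reagent, or 1,2-addition may compete. The fallback sets out from 1 and 2 and comes back at 5. Conjugate addition of 3 promoted by CuI and Me3SiCl gives the racemic silane F7, and Tamao oxidation as in step 2 gives the racemic alcohol F8. Lipase-catalysed transesterification with vinyl acetate (Burkholderia cepacia lipase, t-BuOMe), run past half conversion with an enzyme screened to acetylate the (S)-enantiomer, gives the acetate F9 and leaves (R)-alcohol 5.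

**Step 13.** The ene reaction may take the tertiary allylic hydrogen on C4 instead of the methyl hydrogen, and over-oxidation or retention of selenium may lower the return. The fallback sets out from 28 and comes back at 30. Ene-type chlorination with hypochlorous acid (Ca(OCl)2, solid CO2, CH2Cl2/H2O, 0 °C), which does not touch the electron-poor enone, gives the allylic chloride F10. Oxidation of F10 with N-methylmorpholine N-oxide in MeCN at rt gives 30.

## Further compounds

F1 | step 10 | open-chain Michael adduct, methyl (3R,6S)-3-[(1R,6R)-6-({[tert-butyl(dimethyl)silyl]oxy}methyl)-5,5-dimethyl-2-oxocyclohex-3-en-1-yl]-6-(iodomethyl)-7-methyloct-7-enoate | C=C(C)[C@@H](CI)CC[C@H](CC(=O)OC)[C@H]1C(=O)C=CC(C)(C)[C@@H]1CO[Si](C)(C)C(C)(C)C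
F2 | step 10 | trimethylsilyl dienol ether of F1 (C13=C14–OSiMe3) | C=C(C)[C@@H](CI)CC[C@H](CC(=O)OC)C1=C(O[Si](C)(C)C)C=CC(C)(C)[C@@H]1CO[Si](C)(C)C(C)(C)C
F3 | step 10 | trimethylsilyl dienol ether of 22 | C=C(C)[C@@H]1CC[C@H]([C@@H](C1)C(=O)OC)C1=C(O[Si](C)(C)C)C=CC(C)(C)[C@@H]1CO[Si](C)(C)C(C)(C)C
F4 | step 11 | triethylsilyl dienol ether of 22 | C=C(C)[C@@H]1CC[C@H]([C@@H](C1)C(=O)OC)C1=C(O[Si](CC)(CC)CC)C=CC(C)(C)[C@@H]1CO[Si](C)(C)C(C)(C)C
F5 | step 11 | C13-hydroxymethyl keto ester (free alcohol of 25; C12 trans to C18) | C=C(C)[C@@H]1CC[C@H]([C@@H](C1)C(=O)OC)[C@]1(CO)C(=O)C=CC(C)(C)[C@@H]1CO[Si](C)(C)C(C)(C)C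
F6 | step 12 | C8 epimer of 22 (ester cis to C13) | C=C(C)[C@@H]1CC[C@H]([C@H](C1)C(=O)OC)[C@H]1C(=O)C=CC(C)(C)[C@@H]1CO[Si](C)(C)C(C)(C)C
F7 | step 1 | racemic 5-{[dimethyl(propan-2-yloxy)silyl]methyl}-4,4-dimethylcyclohex-2-en-1-one | O=C1C=CC(C)(C)C(C[Si](C)(C)OC(C)C)C1
F8 | step 1 | racemic 5-(hydroxymethyl)-4,4-dimethylcyclohex-2-en-1-one | O=C1C=CC(C)(C)C(CO)C1
F9 | step 1 | (5S)-5-(acetoxymethyl)-4,4-dimethylcyclohex-2-en-1-one | O=C1C=CC(C)(C)[C@@H](COC(C)=O)C1
F10 | step 13 | allylic chloride of 28 (C3 as CH2Cl) | C=C(CCl)[C@@H]1CC[C@@H]2[C@H](C1)C(=O)OC[C@]21C(=O)C=CC(C)(C)[C@@H]1CO[Si](C)(C)C(C)(C)C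
A1 | alternative 1 | acrylate of the C12 alcohol with the (E,E)-dienyl ketal on C13 (rings C and D closed) | C=CC(=O)OC[C@@]1(/C=C/C=C/C2(C)OCCO2)C(=O)C[C@@H]2OC[C@H]1C2(C)C
A2 | alternative 1 | cis-fused lactone cyclohexene cycloadduct, C4 ketal cis to C13 | CC1(OCCO1)[C@H]1C=C[C@@H]2[C@H](C1)C(=O)OC[C@]21C(=O)C[C@@H]2OC[C@H]1C2(C)C
A3 | alternative 2 | C16 oxyacetic acid of the C13=C19 enone carrying ring A | C=C(C)[C@@H]1CC[C@H]([C@H](C1)C(=O)OC)C1=CC(C)(C)[C@@H](OCC(=O)O)CC1=O
A4 | alternative 2 | bridged hydroxymethyl ketone ester | C=C(C)[C@@H]1CC[C@H]([C@H](C1)C(=O)OC)[C@]1(CO)C(=O)C[C@@H]2OC[C@H]1C2(C)C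
A5 | alternative 3 | (5R)-1-nitro-5-(prop-1-en-2-yl)cyclohex-1-ene | C=C(C)[C@@H]1CCC=C(C1)[N+](=O)[O-]
A6 | alternative 3 | coupled nitro enone with C18 as silylmethyl, ring A trans to C18, C8 epimers | C=C(C)[C@@H]1CC[C@H](C(C1)[N+](=O)[O-])[C@H]1C(=O)C=CC(C)(C)[C@@H]1C[Si](C)(C)OC(C)C
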